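The numbers in the tables come from a simulation on assumed constants; the scatter is artificial.

We cannot read the west run at 9.8 min off the north-west run, though both hold the same charge: the north-west readings stop at 4.9 min, and the time asked is twice that. So we solve the two ends and join them.

the same everywhere: Cat 0.0400 M

|  | Sub | time |
|---|---|---|
| north-west | 0.800 M |  |
| north | 0.320 M |  |
| east | 0.400 M |  |
| west | 0.800 M | 9.8 min |

- north-west run (time / min: [Sub] / M): 0.98: 0.6795; 2.0: 0.5766; 2.9: 0.4880; 3.9: 0.4074; 4.9: 0.3357
- north run (time / min: [Sub] / M): 0.98: 0.2627; 2.0: 0.2131; 2.9: 0.1730; 3.9: 0.1454; 4.9: 0.1157
- east run (time / min: [Sub] / M): 0.98: 0.3330; 2.0: 0.2706; 2.9: 0.2258; 3.9: 0.1869; 4.9: 0.1477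

(scatter of a reading: 0.002 M)

- Overall: Sub -> Prd, with Cat as catalyst.
- Constant volume, constant temperature.
- Bound and free are read together.
- An order is taken over about fifteen percent of the charge, up and down.

1. how the opening rate goes with [Sub] round the charge of the north-west run: the exponent of the rate at two percent of Sub gone to Prd (one fixed amount of Prd, the same in the runs compared)
2. the north run starts with 0.480 M less of Sub than the north-west run, and with no Prd. Compared where both hold the same amount of Sub, once fifteen percent of what the north run was charged with has turned into Prd, is the north run faster, slower or alike (within a tenth)?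
3. Sub in the west run at 9.8 min, as a share of the Sub charged

1. Opening end. Let k be the pseudo-first-order constant, the fall of ln[Sub] per minute. From its charge to its first reading, the north-west run gives k = 0.167 /min.

2. Lean end. The tail constant k_t is the k of the east run from its first reading to its last, a stretch that starts close to the Sub where the north-west readings stop. It comes to 0.207 /min, higher than the opening k.

3. Join. The north-west run at 4.9 min holds 0.3357 M, and the east run at 0.98 min holds 0.3330 M. Yet the north-west run has made 0.464 M of Prd by then, and the east run 0.0670 M. Does that Prd matter? Over nearly the same span of Sub, the north-west run's last interval reads k = 0.194 /min and the east run's first reads 0.187 /min. One reading's scatter moves such a k by 0.00608 /min, so we see no effect of Prd and expect the north run to be alike at equal Sub.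

4. Reckoning. The west run follows the north-west run to 0.3357 M, then runs 4.90 min at k_t, which leaves 0.122 M, or 15.2% of the charge. This second stretch keeps 36.2% of its Sub, less than the 42.0% kept by the equally long first stretch, because k is higher at the lean end.

The forecast gives an order of 0.75, the answer alike, and 14.5%, this last from “k of about 0.215 over 4.9 min”. Our 15.2% stands above its share.

The flask gives an order of 0.73, the north run alike, and 15.6% of the west charge left at 9.8 min.

    Cat + Sub ⇌ Cat.Sub, settled at all times (0.2970 /M)
    Cat.Sub + Cat → Prd + 2 Cat (580.8 /M/min)
    Cat + X → Q
    Sub → Prd (0.03978 /min)

Set against the north-west run at the point compared, the rate ratio of the north run is 1.0. The west run holds 0.125 M at 9.8 min, which is 0.00304 M more than k_t carried it to. On the north run, a second flask, the half-life at k_t is 3.35 min, and that run reaches half of its charge as Prd at 3.45 min.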